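**Retrosynthetic overview**

- Oxolane numbering used here: O1, C2 (Me, bromovinyl), C3 (Cl), C4, C5; C1′ is the ring-bound vinyl carbon, C6 the CBr carbon, C7 the CH2Cl carbon.
- Enabling feature: C1′ (on C2) and C6 (on C5) sit cis on the oxolane, so joining them gives a second five-membered ring O1–C2–C1′–C6–C5, a latent furan; the target is a masked 7-oxabicyclo[2.2.1]heptene.
- Key disconnection: C2–C3 and C5–C4 by an enantioselective Diels–Alder reaction of 2,4-dimethylfuran with 2-chloroacrolein; the oxolane ring and a temporary 2,5-dihydrofuran ring form together, and the formyl group is only an activating group.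
- The formyl group is removed by oxidation and radical decarboxylation, with exo hydrogen delivery fixing the C3 chloride; ozonolysis of the temporary C1′=C6 bond then opens the bicycle to a cis keto-aldehyde.
- Aldehyde to (E)-bromovinyl; methyl ketone to chloromethyl ketone, chelation-controlled methyl addition (C6), then tertiary OH to Br with retention.

Key step: step 1

Remark: 2,4-dimethylfuran and stabilised 2-chloroacrolein are taken as purchasable. The sense of induction in step 1 is assigned by analogy with the behaviour of the (S)-tryptophan-derived catalyst towards 2-haloacroleins (2R adducts), so the (R)-catalyst is specified; its antipode would be used if the opposite sense were found.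

**Route**

Step 1
Reactants: 1 2,4-dimethylfuran; 2 2-chloroacrolein (2-chloroprop-2-enal)
Product: 3 (1S,2S,4S)-2-chloro-1,5-dimethyl-7-oxabicyclo[2.2.1]hept-5-ene-2-carbaldehyde
Conditions: (4R)-2-butyl-4-(1H-indol-3-ylmethyl)-3-(4-methylphenylsulfonyl)-1,3,2-oxazaborolidin-5-one (10 mol%), 1 in excess, CH2Cl2, −78 °C; Et3N quench at −78 °C
Reagents that add atoms: none
Why: This is a Lewis-acid-activated, concerted but asynchronous normal-demand [4+2] cycloaddition in which the boron-bound s-cis enal is attacked first at its CH2 terminus by the unsubstituted α-carbon of the furan, the second bond then closing between the chlorine-bearing carbon and the methylated α-carbon. The closest known reaction type is the oxazaborolidinone-catalysed enantioselective Diels–Alder addition of 2-haloacroleins to furan itself. The oxolane ring (O, the two furan α-carbons, the two enal carbons) is closed by suprafacial [4+2] addition across the furan 2,5-positions, which at the same time creates the temporary 2,5-dihydrofuran ring of the 7-oxabicyclo[2.2.1]heptene. The two bridgehead centres (later C2 and C5) are necessarily cis and their absolute sense is set by the catalyst, whose indole shields one face of the coordinated enal; the chlorine-bearing centre is expected with chlorine endo and formyl exo, as usual for 2-haloacroleins, but it is reset in step 3 and is not critical here. The step needs regioselectivity (chlorinated carbon bonded to the methylated furan carbon); both methyl groups make the free α-carbon the nucleophilic terminus, as known for captodative dienophiles with this furan, and low temperature with a cold amine quench should favour cycloaddition over conjugate arylation.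

Step 2
Reactants: 3 (1S,2S,4S)-2-chloro-1,5-dimethyl-7-oxabicyclo[2.2.1]hept-5-ene-2-carbaldehyde
Product: 4 (1S,2S,4S)-2-chloro-1,5-dimethyl-7-oxabicyclo[2.2.1]hept-5-ene-2-carboxylic acid
Conditions: NaClO2, NaH2PO4, 2-methylbut-2-ene (excess), t-BuOH/H2O, 0 °C to rt
Reagents that add atoms: sodium chlorite (NaClO2), [Na+].[O-]Cl=O
Why: Pinnick oxidation of a hindered, non-enolisable aldehyde is reliable, and the alkene scavenger intercepts HOCl so that the strained ring alkene and the three stereocentres stay untouched.

Step 3
Reactants: 4 (1S,2S,4S)-2-chloro-1,5-dimethyl-7-oxabicyclo[2.2.1]hept-5-ene-2-carboxylic acid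
Product: 7 (1S,4S,6S)-6-chloro-1,3-dimethyl-7-oxabicyclo[2.2.1]hept-2-ene, via acid chloride 5 (not isolated), via thiohydroxamate ester 6 (not isolated)
Conditions: (COCl)2, N,N-dimethylformamide (cat.), CH2Cl2, 0 °C; NaC5H4NOS (sodium salt of 1-hydroxypyridine-2-thione), 4-(dimethylamino)pyridine (cat.), PhH, dark; then Bu3SnH, (PhSe)2 (10 mol%), hν (visible), 10 °C
Reagents that add atoms: none
Why: Barton reductive decarboxylation gives a planar α-chloro radical that should take hydrogen from PhSeH (formed in situ, the fastest donor, to outrun homoallyl rearrangement) on the open exo face next to the oxygen bridge, so chlorine ends endo whatever the configuration of that carbon in 4 and the C3 centre of the target is set by the bicyclic skeleton.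

Step 4
Reactants: 7 (1S,4S,6S)-6-chloro-1,3-dimethyl-7-oxabicyclo[2.2.1]hept-2-ene
Product: 9 (2S,3S,5S)-5-acetyl-3-chloro-2-methyloxolane-2-carbaldehyde, via ozonide 8 (not isolated)
Conditions: O3, CH2Cl2, −78 °C; then Me2S, −78 °C to rt
Reagents that add atoms: ozone, [O-][O+]=O
Why: Ozonolysis with reductive work-up cleaves the only C=C bond, the temporary C1′=C6 link, and should release the 2,5-cis oxolane with a formyl group on the quaternary carbon and an acetyl group on C5 without touching a stereocentre.

Step 5
Reactants: 9 (2S,3S,5S)-5-acetyl-3-chloro-2-methyloxolane-2-carbaldehyde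
Product: 10 1-[(2S,4S,5S)-5-[(E)-2-bromoethenyl]-4-chloro-5-methyloxolan-2-yl]ethan-1-one
Conditions: CHBr3, CrBr2, THF, 0 °C to rt
Reagents that add atoms: bromoform, BrC(Br)Br
Why: Takai olefination with the gem-dichromium reagent from bromoform and divalent chromium is selective for aldehydes over ketones and for E-bromoalkenes, the bromide salt being chosen to avoid bromine–chlorine exchange; no stereocentre is affected.

Step 6
Reactants: 10 1-[(2S,4S,5S)-5-[(E)-2-bromoethenyl]-4-chloro-5-methyloxolan-2-yl]ethan-1-one
Product: 12 2-chloro-1-[(2S,4S,5S)-5-[(E)-2-bromoethenyl]-4-chloro-5-methyloxolan-2-yl]ethan-1-one, via silyl enol ether 11 (not isolated)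
Conditions: LiN(SiMe3)2, Me3SiCl, THF, −78 °C; then N-chlorosuccinimide, NaHCO3, THF, −20 to 0 °C
Reagents that add atoms: N-chlorosuccinimide, O=C1CCC(=O)N1Cl
Why: Kinetic deprotonation with in-situ silyl trapping should occur at the methyl group and not at the hindered α-alkoxy methine, and chlorination of a silyl enol ether with N-chlorosuccinimide is a standard route to chloromethyl ketones; C5 is not enolised and keeps its configuration.

Step 7
Reactants: 12 2-chloro-1-[(2S,4S,5S)-5-[(E)-2-bromoethenyl]-4-chloro-5-methyloxolan-2-yl]ethan-1-one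
Product: 13 (2S)-1-chloro-2-[(2S,4S,5S)-5-[(E)-2-bromoethenyl]-4-chloro-5-methyloxolan-2-yl]propan-2-ol
Conditions: MgBr2·OEt2, CH2Cl2, −78 °C; MeMgBr (Et2O), −78 °C; sat. aq. NH4Cl at −78 °C
Reagents that add atoms: methylmagnesium bromide (MeMgBr), C[Mg]Br
Why: Grignard addition under chelation control: magnesium bridges the ring oxygen and the ketone oxygen in a five-membered chelate and methyl should attack from the face of the small C5 hydrogen, giving the 2S carbinol with the CH2Cl carbon already in place; the cold quench prevents epoxide closure.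

Step 8
Reactants: 13 (2S)-1-chloro-2-[(2S,4S,5S)-5-[(E)-2-bromoethenyl]-4-chloro-5-methyloxolan-2-yl]propan-2-ol
Product: 14 (2S,3S,5S)-2-[(E)-2-bromoethenyl]-5-[(2S)-2-bromo-1-chloropropan-2-yl]-3-chloro-2-methyloxolane
Conditions: Me3SiBr (2.2 equiv), CH2Cl2, −40 to 0 °C
Reagents that add atoms: bromotrimethylsilane, C[Si](C)(C)Br
Why: Proposed new method: silylation and protonation turn the tertiary hydroxyl into a leaving group whose departure is assisted from the rear by the adjacent ring oxygen (and, less so, by the β-chlorine), giving a bridged oxiranium ion instead of an open cation, which the two β-heteroatoms disfavour; bromide then opens the bridge at the tertiary carbon with a second inversion, so C6 should keep its configuration (net retention). The closest known reaction types are the conversion of tertiary alcohols into bromides with Me3SiBr or HBr and the stereospecific oxiranium-mediated substitutions and ring expansions of 2-(1-sulfonyloxyalkyl)oxolanes.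

**Compound list**

1 | 2,4-dimethylfuran | Cc1cc(C)co1 | starting material
2 | 2-chloroacrolein (2-chloroprop-2-enal) | C=C(Cl)C=O | starting material
3 | (1S,2S,4S)-2-chloro-1,5-dimethyl-7-oxabicyclo[2.2.1]hept-5-ene-2-carbaldehyde (Cl endo, CHO exo) | O=C[C@]1(Cl)C[C@@H]2O[C@@]1(C)C=C2C | intermediate
4 | (1S,2S,4S)-2-chloro-1,5-dimethyl-7-oxabicyclo[2.2.1]hept-5-ene-2-carboxylic acid | OC(=O)[C@]1(Cl)C[C@@H]2O[C@@]1(C)C=C2C | intermediate
5 | (1S,2S,4S)-2-chloro-1,5-dimethyl-7-oxabicyclo[2.2.1]hept-5-ene-2-carbonyl chloride | ClC(=O)[C@]1(Cl)C[C@@H]2O[C@@]1(C)C=C2C | intermediate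
6 | 2-thioxopyridin-1(2H)-yl (1S,2S,4S)-2-chloro-1,5-dimethyl-7-oxabicyclo[2.2.1]hept-5-ene-2-carboxylate | S=c1ccccn1OC(=O)[C@]2(Cl)C[C@@H]3O[C@@]2(C)C=C3C | intermediate
7 | (1S,4S,6S)-6-chloro-1,3-dimethyl-7-oxabicyclo[2.2.1]hept-2-ene (Cl endo) | Cl[C@H]1C[C@@H]2O[C@@]1(C)C=C2C | intermediate
8 | secondary ozonide of 7 (1,2,4-trioxolane bridging the two former alkene carbons; configuration at these two carbons not specified) | CC12OOC(O1)[C@]3(C)O[C@H]2C[C@@H]3Cl | intermediate
9 | (2S,3S,5S)-5-acetyl-3-chloro-2-methyloxolane-2-carbaldehyde | CC(=O)[C@@H]1C[C@H](Cl)[C@](C)(C=O)O1 | intermediate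
10 | 1-[(2S,4S,5S)-5-[(E)-2-bromoethenyl]-4-chloro-5-methyloxolan-2-yl]ethan-1-one | CC(=O)[C@@H]1C[C@H](Cl)[C@](C)(/C=C/Br)O1 | intermediate
11 | trimethylsilyl enol ether of 10 (terminal, CH2=C(OSiMe3)–) | C=C(O[Si](C)(C)C)[C@@H]1C[C@H](Cl)[C@](C)(/C=C/Br)O1 | intermediate
12 | 2-chloro-1-[(2S,4S,5S)-5-[(E)-2-bromoethenyl]-4-chloro-5-methyloxolan-2-yl]ethan-1-one | ClCC(=O)[C@@H]1C[C@H](Cl)[C@](C)(/C=C/Br)O1 | intermediate
13 | (2S)-1-chloro-2-[(2S,4S,5S)-5-[(E)-2-bromoethenyl]-4-chloro-5-methyloxolan-2-yl]propan-2-ol | C[C@@](O)(CCl)[C@@H]1C[C@H](Cl)[C@](C)(/C=C/Br)O1 | intermediate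
14 | (2S,3S,5S)-2-[(E)-2-bromoethenyl]-5-[(2S)-2-bromo-1-chloropropan-2-yl]-3-chloro-2-methyloxolane | C[C@@](Br)(CCl)[C@@H]1C[C@H](Cl)[C@](C)(/C=C/Br)O1 | target

**Step count and risks**

Total step count: 8. Longest linear sequence: 8 steps (fully linear from 1 and 2).

Steps most likely to fail:

1. Step 8 (proposed new method). The bridged ion may leak to an open tertiary cation, losing the configuration at C6. Bromide may instead open the bridge at C5 (ring expansion to a bromotetrahydropyran). Elimination or halogen scrambling through a chloronium ion may also compete. Fallback with known reactions, setting out from 10: Wittig methylenation (Ph3P=CH2 from Ph3PCH3Br and KN(SiMe3)2, THF, −78 to 0 °C) should give (2S,3S,5S)-2-[(E)-2-bromoethenyl]-3-chloro-2-methyl-5-(prop-1-en-2-yl)oxolane F1. Ene-type allylic chlorination of the isopropenyl group (Ca(OCl)2, solid CO2, CH2Cl2/H2O, 0 °C) should give (2S,3S,5S)-2-[(E)-2-bromoethenyl]-3-chloro-5-(3-chloroprop-1-en-2-yl)-2-methyloxolane F2. Ionic Markovnikov addition of HBr (gas, CH2Cl2, −78 °C, dark) should then give 14 together with its side-chain epimer (2S,3S,5S)-2-[(E)-2-bromoethenyl]-5-[(2R)-2-bromo-1-chloropropan-2-yl]-3-chloro-2-methyloxolane F3. This fallback does not control C6; the epimer ratio is not predicted and the two would have to be separated by preparative HPLC. It returns to the route at 14.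

2. Step 3. The homoallylic α-chloro radical may close onto the ring alkene (cyclopropylcarbinyl-type rearrangement) before hydrogen transfer, and exo selectivity of the hydrogen transfer may erode. Fallback, setting out from 4, removes the alkene first. Exo dihydroxylation (OsO4 cat., N-methylmorpholine N-oxide, acetone/H2O) should give (1S,2S,4S,5R,6S)-2-chloro-5,6-dihydroxy-1,5-dimethyl-7-oxabicyclo[2.2.1]heptane-2-carboxylic acid F4. Acetal formation (2-methoxypropene, pyridinium tosylate) gives its 5-exo,6-exo-O-isopropylidene derivative F5. The same decarboxylation sequence then runs through the acetonide acid chloride F6 and the acetonide thiohydroxamate ester F7 to the 2-endo-chloro-5-exo,6-exo-isopropylidenedioxy-1,5-dimethyl-7-oxabicyclo[2.2.1]heptane F8, now without a competing radical cyclisation. Periodic acid (H5IO6, EtOAc, rt) should hydrolyse the acetal and cleave the glycol in one pot to give 9, where the fallback rejoins the route.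

3. Step 1. The electron-rich furan may undergo conjugate (Friedel–Crafts-type) alkylation or acid-induced opening of the adduct instead of clean cycloaddition, and enantioselectivity with a disubstituted furan may be insufficient. Fallback, setting out from 1, replaces catalysis by resolution. Uncatalysed cycloaddition with 2-chloroacryloyl chloride (C=C(Cl)C(Cl)=O; CH2Cl2, 0 °C) should give racemic 2-chloro-1,5-dimethyl-7-oxabicyclo[2.2.1]hept-5-ene-2-carbonyl chloride F9 as a mixture of epimers at the chlorinated carbon. Hydrolysis (aq. NaHCO3, then acid) and crystallisation should give the racemic endo-chloro acid F10. Resolution through the 1-phenylethylammonium salt of the (1S,2S,4S) acid F11 (using the amine enantiomer that makes this salt the less soluble one, chosen by trial) and acidification should return enantiopure 4, where the fallback rejoins the route.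

Further compounds
F1 | step 8 | (2S,3S,5S)-2-[(E)-2-bromoethenyl]-3-chloro-2-methyl-5-(prop-1-en-2-yl)oxolane | C=C(C)[C@@H]1C[C@H](Cl)[C@](C)(/C=C/Br)O1
F2 | step 8 | (2S,3S,5S)-2-[(E)-2-bromoethenyl]-3-chloro-5-(3-chloroprop-1-en-2-yl)-2-methyloxolane | C=C(CCl)[C@@H]1C[C@H](Cl)[C@](C)(/C=C/Br)O1
F3 | step 8 | (2S,3S,5S)-2-[(E)-2-bromoethenyl]-5-[(2R)-2-bromo-1-chloropropan-2-yl]-3-chloro-2-methyloxolane | C[C@](Br)(CCl)[C@@H]1C[C@H](Cl)[C@](C)(/C=C/Br)O1
F4 | step 3 | (1S,2S,4S,5R,6S)-2-chloro-5,6-dihydroxy-1,5-dimethyl-7-oxabicyclo[2.2.1]heptane-2-carboxylic acid (diol exo) | OC(=O)[C@]1(Cl)C[C@@H]2O[C@@]1(C)[C@@H](O)[C@@]2(C)O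
F5 | step 3 | 5-exo,6-exo-O-isopropylidene derivative of F4 | OC(=O)[C@]1(Cl)C[C@@H]2O[C@@]1(C)[C@H]3OC(C)(C)O[C@@]23C
F6 | step 3 | acid chloride of F5 | ClC(=O)[C@]1(Cl)C[C@@H]2O[C@@]1(C)[C@H]3OC(C)(C)O[C@@]23C
F7 | step 3 | 2-thioxopyridin-1(2H)-yl ester of F5 | S=c1ccccn1OC(=O)[C@]2(Cl)C[C@@H]3O[C@@]2(C)[C@H]4OC(C)(C)O[C@@]34C
F8 | step 3 | 2-endo-chloro-5-exo,6-exo-isopropylidenedioxy-1,5-dimethyl-7-oxabicyclo[2.2.1]heptane | Cl[C@H]1C[C@@H]2O[C@@]1(C)[C@H]3OC(C)(C)O[C@@]23C
F9 | step 1 | racemic 2-chloro-1,5-dimethyl-7-oxabicyclo[2.2.1]hept-5-ene-2-carbonyl chloride (epimer mixture at the chlorinated carbon) | ClC(=O)C1(Cl)CC2OC1(C)C=C2C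
F10 | step 1 | racemic (1S*,2S*,4S*)-2-chloro-1,5-dimethyl-7-oxabicyclo[2.2.1]hept-5-ene-2-carboxylic acid | OC(=O)[C@]1(Cl)C[C@@H]2O[C@@]1(C)C=C2C.OC(=O)[C@@]1(Cl)C[C@H]2O[C@]1(C)C=C2C
F11 | step 1 | 1-phenylethylammonium (1S,2S,4S)-2-chloro-1,5-dimethyl-7-oxabicyclo[2.2.1]hept-5-ene-2-carboxylate (amine drawn without its configuration) | CC([NH3+])c1ccccc1.[O-]C(=O)[C@]1(Cl)C[C@@H]2O[C@@]1(C)C=C2C
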